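The naphthalene (C1 bears aryl ring C, C2 the CH2–ring D benzyl, C3 a hydroxyl; ring A = C4a, C5 OMe, C6 OH, C7 OMe, C8, C8a) is cut at C1–C8a and C4–C4a. The exploited feature is that ring A is intact syringol: its carbon para to the hydroxyl becomes C8a and the neighbouring carbon, ortho to a methoxyl, becomes C4a. In one acid-mediated operation syringol adds to the enone β-carbon C1, the acetal carbon C4 closes ring B onto C4a, and loss of methanol aromatises ring B to the C3 naphthol. The precursor is an (E)-α-benzyl-β-aryl enone with an α-keto dimethyl acetal (C3, C4), its ring C and ring D phenols masked as 4-(trifluoromethyl)benzyl ethers.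

Key step: step 6

Remark on the protecting groups: 4-(trifluoromethyl)benzyl ethers are chosen for the ring C and ring D phenols because this electron-poor benzyl group should not ionise under the acid of step 6, so no benzyl transfer to syringol is expected. It should also survive base and the alkene hydrogenation and still be removable by hydrogenolysis. The carbon skeletons of the key-step precursor 8 and product 12 are unaffected by this choice.

Remark on stereochemistry: the target SMILES defines no stereo-element. Intermediates 10 and 11 are racemic diastereomer mixtures whose stereocentres are erased within step 6. If the C1–ring C biaryl axis is configurationally stable, it is formed as the racemate.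

Assumption: compounds 1, 3, 6, 9 and 4-(trifluoromethyl)benzyl bromide are taken as commercial.

Step 1
Reactants: 1 vanillin (4-hydroxy-3-methoxybenzaldehyde)
Product: 2 3-methoxy-4-{[4-(trifluoromethyl)benzyl]oxy}benzaldehyde
Conditions: 4-(CF3)C6H4CH2Br (1.1 equiv), K2CO3, DMF, 60 °C
Reagents that add atoms: 4-(trifluoromethyl)benzyl bromide, FC(F)(F)c1ccc(CBr)cc1
Why: Williamson ether synthesis, in which the phenoxide formed by K2CO3 is alkylated by the benzylic bromide (SN2) while the aldehyde stays inert.

Step 2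
Reactants: 2 3-methoxy-4-{[4-(trifluoromethyl)benzyl]oxy}benzaldehyde; 3 1,1-dimethoxypropan-2-one (methylglyoxal dimethyl acetal)
Product: 4 (E)-1,1-dimethoxy-4-(3-methoxy-4-{[4-(trifluoromethyl)benzyl]oxy}phenyl)but-3-en-2-one
Conditions: 3 (2 equiv), NaOH, MeOH/H2O, 0 °C to rt
Reagents that add atoms: none
Why: Claisen–Schmidt condensation, in which the aldehyde cannot enolise, the methyl group is the only position of 3 whose aldol can dehydrate, and E1cB loss of water should give the more stable E enone.

Step 3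
Reactants: 4 (E)-1,1-dimethoxy-4-(3-methoxy-4-{[4-(trifluoromethyl)benzyl]oxy}phenyl)but-3-en-2-one
Product: 5 1,1-dimethoxy-4-(3-methoxy-4-{[4-(trifluoromethyl)benzyl]oxy}phenyl)butan-2-one
Conditions: H2 (1 atm), 10% Pd/C, Ph2S (cat.), EtOAc, rt
Reagents that add atoms: none
Why: Chemoselective catalytic hydrogenation of the conjugated C=C on sulfide-poisoned palladium on carbon, which should spare the ketone, the acetal and the aryl benzyl-type ether (the electron-poor benzyl group is in addition slow to hydrogenolyse).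

Step 4
Reactants: 6 4-hydroxy-2-methoxybenzaldehyde
Product: 7 2-methoxy-4-{[4-(trifluoromethyl)benzyl]oxy}benzaldehyde
Conditions: 4-(CF3)C6H4CH2Br (1.1 equiv), K2CO3, DMF, 60 °C
Reagents that add atoms: 4-(trifluoromethyl)benzyl bromide, FC(F)(F)c1ccc(CBr)cc1
Why: Williamson ether synthesis at the only phenol, as in step 1.

Step 5
Reactants: 5 1,1-dimethoxy-4-(3-methoxy-4-{[4-(trifluoromethyl)benzyl]oxy}phenyl)butan-2-one; 7 2-methoxy-4-{[4-(trifluoromethyl)benzyl]oxy}benzaldehyde
Product: 8 (E)-1,1-dimethoxy-4-(2-methoxy-4-{[4-(trifluoromethyl)benzyl]oxy}phenyl)-3-(3-methoxy-4-{[4-(trifluoromethyl)benzyl]oxy}benzyl)but-3-en-2-one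
Conditions: KOH, MeOH, 50 °C
Reagents that add atoms: none
Why: Claisen–Schmidt condensation at the only methylene next to the ketone (the acetal methine cannot give an enone and the aldehyde has no α-hydrogen), with E1cB dehydration expected to place ring C trans to the acyl group.

Step 6
Reactants: 8 (E)-1,1-dimethoxy-4-(2-methoxy-4-{[4-(trifluoromethyl)benzyl]oxy}phenyl)-3-(3-methoxy-4-{[4-(trifluoromethyl)benzyl]oxy}benzyl)but-3-en-2-one; 9 syringol (2,6-dimethoxyphenol)
Product: 12 5,7-dimethoxy-1-(2-methoxy-4-{[4-(trifluoromethyl)benzyl]oxy}phenyl)-2-(3-methoxy-4-{[4-(trifluoromethyl)benzyl]oxy}benzyl)naphthalene-3,6-diol, via conjugate adduct ketone 10 (not isolated), via methoxytetralone 11 (not isolated)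
Conditions: 9 (3 equiv), TfOH (0.3 equiv), HFIP/CH2Cl2 (1:4), 0 °C then 40 °C, Ar
Reagents that add atoms: none
Why: Proposed new method: TfOH protonates the enone carbonyl of 8 to a C1 cation stabilised by the ortho-methoxy and para-alkoxy groups of ring C, which free syringol captures through its carbon para to the hydroxyl (C1–C8a bond, giving 10); on warming the α-keto acetal ionises and its oxocarbenium carbon C4 attacks the adjacent ring A carbon C4a (giving 11), and enolisation towards C2 followed by 1,4-elimination of methanol aromatises ring B. The closest known reactions are acid-catalysed Friedel–Crafts conjugate addition of phenols to enones and Bradsher-type cyclodehydration of aryl acetals, here merged into one benzannulation of an unfunctionalised phenol. Ring B closes in a 6-exo-trig Friedel–Crafts mode onto the oxocarbenium ion. No stereocentre survives, because C1, C2 and C4 of 10 and 11 all become sp2 on aromatisation. The step needs syringol to react first through its para carbon and then through C4a in preference to ring D: the hydroxyl directs the first bond para, the two neighbouring carbons are equivalent by symmetry and each is activated by an ortho and a para methoxyl (the competing ring D carbon has only one para methoxyl, the free ortho carbon of ring C none), and the carbonyl-destabilised oxocarbenium ion should form more slowly than the protonated enone is consumed, so the acetal should not alkylate syringol or ring D first. The 4-(trifluoromethyl)benzyl ethers should not ionise under these conditions, which should prevent benzyl transfer to syringol.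

Step 7
Reactants: 12 5,7-dimethoxy-1-(2-methoxy-4-{[4-(trifluoromethyl)benzyl]oxy}phenyl)-2-(3-methoxy-4-{[4-(trifluoromethyl)benzyl]oxy}benzyl)naphthalene-3,6-diol
Product: 13 1-(4-hydroxy-2-methoxyphenyl)-2-(4-hydroxy-3-methoxybenzyl)-5,7-dimethoxynaphthalene-3,6-diol (CNP0000246.0)
Conditions: H2 (3 atm), Pd(OH)2/C, EtOAc/MeOH, rt
Reagents that add atoms: none
Why: Catalytic hydrogenolysis of the two aryl benzyl-type C–O bonds, to which aryl methyl ethers, free phenols and the naphthalene are inert, should reveal the last two hydroxyls.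

Compound list
1 | vanillin (4-hydroxy-3-methoxybenzaldehyde) | COc1cc(C=O)ccc1O | starting material
2 | 3-methoxy-4-{[4-(trifluoromethyl)benzyl]oxy}benzaldehyde | COc1cc(C=O)ccc1OCc1ccc(cc1)C(F)(F)F | intermediate
3 | 1,1-dimethoxypropan-2-one (methylglyoxal dimethyl acetal) | CC(=O)C(OC)OC | starting material
4 | (E)-1,1-dimethoxy-4-(3-methoxy-4-{[4-(trifluoromethyl)benzyl]oxy}phenyl)but-3-en-2-one | COc1cc(/C=C/C(=O)C(OC)OC)ccc1OCc1ccc(cc1)C(F)(F)F | intermediate
5 | 1,1-dimethoxy-4-(3-methoxy-4-{[4-(trifluoromethyl)benzyl]oxy}phenyl)butan-2-one | COc1cc(CCC(=O)C(OC)OC)ccc1OCc1ccc(cc1)C(F)(F)F | intermediate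
6 | 4-hydroxy-2-methoxybenzaldehyde | COc1cc(O)ccc1C=O | starting material
7 | 2-methoxy-4-{[4-(trifluoromethyl)benzyl]oxy}benzaldehyde | COc1cc(OCc2ccc(cc2)C(F)(F)F)ccc1C=O | intermediate
8 | (E)-1,1-dimethoxy-4-(2-methoxy-4-{[4-(trifluoromethyl)benzyl]oxy}phenyl)-3-(3-methoxy-4-{[4-(trifluoromethyl)benzyl]oxy}benzyl)but-3-en-2-one (key-step precursor) | COc1cc(C/C(=C\c2ccc(OCc3ccc(cc3)C(F)(F)F)cc2OC)C(=O)C(OC)OC)ccc1OCc1ccc(cc1)C(F)(F)F | intermediate
9 | syringol (2,6-dimethoxyphenol) | COc1cccc(OC)c1O | starting material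
10 | 4-(4-hydroxy-3,5-dimethoxyphenyl)-1,1-dimethoxy-4-(2-methoxy-4-{[4-(trifluoromethyl)benzyl]oxy}phenyl)-3-(3-methoxy-4-{[4-(trifluoromethyl)benzyl]oxy}benzyl)butan-2-one (conjugate adduct ketone; racemic diastereomer mixture, not isolated) | COc1cc(CC(C(c2cc(OC)c(O)c(OC)c2)c2ccc(OCc3ccc(cc3)C(F)(F)F)cc2OC)C(=O)C(OC)OC)ccc1OCc1ccc(cc1)C(F)(F)F | intermediate
11 | 6-hydroxy-4,5,7-trimethoxy-1-(2-methoxy-4-{[4-(trifluoromethyl)benzyl]oxy}phenyl)-2-(3-methoxy-4-{[4-(trifluoromethyl)benzyl]oxy}benzyl)-1,2,3,4-tetrahydronaphthalen-3-one (target numbering; a 1-methoxy-2-tetralone; racemic diastereomer mixture, not isolated) | COC1C(=O)C(Cc2ccc(OCc3ccc(cc3)C(F)(F)F)c(OC)c2)C(c2ccc(OCc3ccc(cc3)C(F)(F)F)cc2OC)c2cc(OC)c(O)c(OC)c12 | intermediate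
12 | 5,7-dimethoxy-1-(2-methoxy-4-{[4-(trifluoromethyl)benzyl]oxy}phenyl)-2-(3-methoxy-4-{[4-(trifluoromethyl)benzyl]oxy}benzyl)naphthalene-3,6-diol (key-step product) | COc1cc(Cc2c(O)cc3c(OC)c(O)c(OC)cc3c2-c2ccc(OCc4ccc(cc4)C(F)(F)F)cc2OC)ccc1OCc1ccc(cc1)C(F)(F)F | intermediate
13 | 1-(4-hydroxy-2-methoxyphenyl)-2-(4-hydroxy-3-methoxybenzyl)-5,7-dimethoxynaphthalene-3,6-diol (CNP0000246.0) | COc1cc(Cc2c(O)cc3c(OC)c(O)c(OC)cc3c2-c2ccc(O)cc2OC)ccc1O | target

Total step count: 7. Longest linear sequence: 6 (steps 1, 2, 3, 5, 6, 7); step 4 is a one-step branch.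

Steps most likely to fail

Step 6. The cascade may be diverted in several ways:
- premature ionisation of the acetal, with closure onto ring D before syringol has added;
- intramolecular capture of the C1 cation by ring D;
- attack of syringol through a carbon other than the para carbon;
- oligomerisation through the electron-rich ring C.

The fallback uses known chemistry, forms the two bonds in separate operations and fixes the site on ring A with a carbon–metal bond. It sets out from 8 and comes back to the route at 12. Commercial 4-bromo-2,6-dimethoxyphenol F1 would be silylated (TBSCl, imidazole, DMF) to (4-bromo-2,6-dimethoxyphenoxy)(tert-butyl)dimethylsilane F2 and converted with Mg in THF into [4-(tert-butyldimethylsilyloxy)-3,5-dimethoxyphenyl]magnesium bromide F3. Copper-catalysed conjugate addition of F3 to 8 (CuBr·SMe2 cat., Me3SiCl, THF, −78 to −20 °C) should give the trimethylsilyl enol ether F4. Dilute acid work-up should hydrolyse F4 to the β,β-diaryl ketone F5, in which the C1–C8a bond is in place without regiochemical ambiguity. Bradsher-type cyclodehydration of the α-keto acetal of F5 (TsOH, toluene, 80 °C) should then close C4–C4a and aromatise ring B to the silyl-protected naphthol F6. Bu4NF in THF would cleave the silyl ether to give 12.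

Step 5. Condensation at the hindered methylene with an electron-rich aldehyde may be slow, may revert by retro-aldol cleavage, or may be followed by base-mediated migration of the double bond into conjugation with ring D. The fallback is a kinetic, directed aldol with separate dehydration, setting out from 5 and 7 and coming back at 8. Ketone 5 would be deprotonated at the methylene with LiN(iPr)2 (THF, −78 °C) and treated with 7 to give the β-hydroxy ketone F7 (diastereomer mixture), which is isolated. MsCl/Et3N (CH2Cl2, 0 °C) should convert F7 into the mesylate F8, and DBU in the same flask should eliminate it (E1cB) to 8. Under these conditions neither retro-aldol nor allylic isomerisation should operate.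

Step 3. Over-reduction (hydrogenolysis of the benzylic C–O bond or reduction of the activated ketone) or stalling on the poisoned catalyst may occur. The fallback postpones protection, setting out from 1 and 3 and coming back at 5. Vanillin 1 itself would be condensed with 3 (NaOH, MeOH/H2O, Claisen–Schmidt) to (E)-4-(4-hydroxy-3-methoxyphenyl)-1,1-dimethoxybut-3-en-2-one F9. With no benzylic ether present, F9 would be hydrogenated over unpoisoned Pd/C (H2, EtOAc) to 4-(4-hydroxy-3-methoxyphenyl)-1,1-dimethoxybutan-2-one F10. O-Alkylation of F10 with 4-(trifluoromethyl)benzyl bromide and K2CO3 in DMF should give 5.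

Further compounds
F1 | step 6 | 4-bromo-2,6-dimethoxyphenol | COc1cc(Br)cc(OC)c1O
F2 | step 6 | (4-bromo-2,6-dimethoxyphenoxy)(tert-butyl)dimethylsilane | COc1cc(Br)cc(OC)c1O[Si](C)(C)C(C)(C)C
F3 | step 6 | [4-(tert-butyldimethylsilyloxy)-3,5-dimethoxyphenyl]magnesium bromide | COc1cc([Mg]Br)cc(OC)c1O[Si](C)(C)C(C)(C)C
F4 | step 6 | trimethylsilyl enol ether of the conjugate adduct: 4-[4-(tert-butyldimethylsilyloxy)-3,5-dimethoxyphenyl]-1,1-dimethoxy-4-(2-methoxy-4-{[4-(trifluoromethyl)benzyl]oxy}phenyl)-3-(3-methoxy-4-{[4-(trifluoromethyl)benzyl]oxy}benzyl)-2-(trimethylsilyloxy)but-2-ene (racemic, alkene geometry undefined) | COc1cc(CC(=C(O[Si](C)(C)C)C(OC)OC)C(c2cc(OC)c(O[Si](C)(C)C(C)(C)C)c(OC)c2)c2ccc(OCc3ccc(cc3)C(F)(F)F)cc2OC)ccc1OCc1ccc(cc1)C(F)(F)F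
F5 | step 6 | 4-[4-(tert-butyldimethylsilyloxy)-3,5-dimethoxyphenyl]-1,1-dimethoxy-4-(2-methoxy-4-{[4-(trifluoromethyl)benzyl]oxy}phenyl)-3-(3-methoxy-4-{[4-(trifluoromethyl)benzyl]oxy}benzyl)butan-2-one (racemic diastereomer mixture) | COc1cc(CC(C(c2cc(OC)c(O[Si](C)(C)C(C)(C)C)c(OC)c2)c2ccc(OCc3ccc(cc3)C(F)(F)F)cc2OC)C(=O)C(OC)OC)ccc1OCc1ccc(cc1)C(F)(F)F
F6 | step 6 | 6-(tert-butyldimethylsilyloxy)-5,7-dimethoxy-1-(2-methoxy-4-{[4-(trifluoromethyl)benzyl]oxy}phenyl)-2-(3-methoxy-4-{[4-(trifluoromethyl)benzyl]oxy}benzyl)naphthalen-3-ol | COc1cc(Cc2c(O)cc3c(OC)c(O[Si](C)(C)C(C)(C)C)c(OC)cc3c2-c2ccc(OCc4ccc(cc4)C(F)(F)F)cc2OC)ccc1OCc1ccc(cc1)C(F)(F)F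
F7 | step 5 | 4-hydroxy-1,1-dimethoxy-4-(2-methoxy-4-{[4-(trifluoromethyl)benzyl]oxy}phenyl)-3-(3-methoxy-4-{[4-(trifluoromethyl)benzyl]oxy}benzyl)butan-2-one (racemic diastereomer mixture) | COc1cc(CC(C(O)c2ccc(OCc3ccc(cc3)C(F)(F)F)cc2OC)C(=O)C(OC)OC)ccc1OCc1ccc(cc1)C(F)(F)F
F8 | step 5 | methanesulfonate of F7: 4,4-dimethoxy-1-(2-methoxy-4-{[4-(trifluoromethyl)benzyl]oxy}phenyl)-2-(3-methoxy-4-{[4-(trifluoromethyl)benzyl]oxy}benzyl)-3-oxobutyl methanesulfonate (racemic diastereomer mixture) | COc1cc(CC(C(OS(C)(=O)=O)c2ccc(OCc3ccc(cc3)C(F)(F)F)cc2OC)C(=O)C(OC)OC)ccc1OCc1ccc(cc1)C(F)(F)F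
F9 | step 3 | (E)-4-(4-hydroxy-3-methoxyphenyl)-1,1-dimethoxybut-3-en-2-one | COc1cc(/C=C/C(=O)C(OC)OC)ccc1O
F10 | step 3 | 4-(4-hydroxy-3-methoxyphenyl)-1,1-dimethoxybutan-2-one | COc1cc(CCC(=O)C(OC)OC)ccc1O
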